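The flavan is cut at C2–C3 of ring C, after placing a formyl group on C3 as a temporary handle. The feature exploited is the hydrogen on C2, a carbon bonded to O1 and to ring B: it stands in a 1,5 relation to C4 (C2, O1, C8a, C4a, C4) and can travel there as hydride. In a single amine-catalysed internal redox this shift occurs and C3 then bonds to C2, closing ring C and setting C2 and C3. The precursor is the (E)-cinnamaldehyde of ring A that carries ring B as a 3,4,5-trimethoxybenzyl ether on the ortho oxygen, flanked by the future 8-methoxy group. Decarbonylation then removes the handle.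

Key step: step 3

Remark: the precursor is kept as the pentamethyl ether, since masking a methoxy group to strengthen the ring B donor (its para methoxy is twisted by two neighbours) or the ring A acceptor (damped by the 7-methoxy group) would cost steps, so a strong acid cocatalyst answers both; the sense of induction is taken from the usual steric model of diarylprolinol silyl ethers, which calls for the (R)-amine.

Step 1
Reactants: 1 2-hydroxy-3,4-dimethoxybenzaldehyde; 2 3,4,5-trimethoxybenzyl chloride
Product: 3 3,4-dimethoxy-2-(3,4,5-trimethoxybenzyloxy)benzaldehyde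
Conditions: K2CO3, DMF, 60 °C
Reagents that add atoms: none
Why: Williamson ether synthesis: K2CO3 forms the phenoxide of 1, which displaces chloride from the benzylic halide 2 by SN2 substitution, while the aldehyde is untouched.

Step 2
Reactants: 3 3,4-dimethoxy-2-(3,4,5-trimethoxybenzyloxy)benzaldehyde; 4 (triphenylphosphoranylidene)acetaldehyde
Product: 5 (E)-3-[3,4-dimethoxy-2-(3,4,5-trimethoxybenzyloxy)phenyl]prop-2-enal
Conditions: 4 (1.2 equiv), toluene, 80 °C
Reagents that add atoms: none
Why: Wittig olefination with the formyl-stabilised ylide is E-selective and adds C3 and the aldehyde carbon in one step, and the product enal, a vinylogous and less electrophilic aldehyde, should react only slowly with the small excess of ylide.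

Step 3
Reactants: 5 (E)-3-[3,4-dimethoxy-2-(3,4,5-trimethoxybenzyloxy)phenyl]prop-2-enal
Product: 9 trans-(2S,3S)-7,8-dimethoxy-2-(3,4,5-trimethoxyphenyl)chroman-3-carbaldehyde, via iminium ion 6 (not isolated), via oxocarbenium enamine 7 (not isolated), via ring-closed iminium ion 8 (not isolated)
Conditions: (R)-2-{bis[3,5-bis(trifluoromethyl)phenyl](trimethylsilyloxy)methyl}pyrrolidine (20 mol %), 2,4-dinitrobenzenesulfonic acid (20 mol %), ClCH2CHCl2, 40 °C; trans isomer separated on SiO2
Reagents that add atoms: none
Why: Proposed new method: the (R)-amine and the sulfonic acid convert 5 into iminium ion 6, whose β-carbon (C4) takes hydride in a suprafacial 1,5-shift from the O–CH2 carbon, which the flanking methoxy group on ring A twists out of the ring plane and over C4; this gives cation 7, an E-oxocarbenium ion (C2) stabilised by O1 and ring B next to an E-enamine (C3). C3 then adds to C2 in a Mannich-like 6-endo-trig closure (endo for O1=C2, exo for the enamine C=C) that forms the C2–C3 bond and ring C, and hydrolysis of 8 frees 9 and the amine. The closest known reaction types are the chiral-amine-catalysed hydride shift/cyclisation of ortho-(dialkylamino)cinnamaldehydes to tetrahydroquinoline-3-carbaldehydes and the Lewis-acid-catalysed hydride shift/cyclisation of aryl benzyl ethers bearing an ortho alkylidene malonate; an aryl benzyl ether as donor toward an iminium ion is the untested part. C3 should be set as (S) because the E-enamine reacts through the face remote from the diaryl(silyloxy)methyl group of the (R)-amine, as in enamine α-functionalisations with this catalyst class, and C2 should follow as (S) because the E-oxocarbenium ion closes through a chair-like transition state with ring B and the iminium-bearing carbon both pseudo-equatorial (trans). The step needs hydride transfer to outrun acid cleavage of the benzyl ether and hydrolysis of the oxocarbenium ion, secured by the intramolecular six-atom array and by the benzylic C–H being the only C–H bond 1,5 to C4; it also needs trans closure, because C3 is removed later and the trans/cis selectivity alone decides the enantiopurity at C2, so the trans isomer is separated before any epimerisation at C3.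

Step 4
Reactants: 9 trans-(2S,3S)-7,8-dimethoxy-2-(3,4,5-trimethoxyphenyl)chroman-3-carbaldehyde
Product: 10 (2S)-7,8,3',4',5'-pentamethoxyflavan
Conditions: RhCl(PPh3)3 (monovalent rhodium, 1.1 equiv), degassed PhCN, 130 °C
Reagents that add atoms: none
Why: Tsuji–Wilkinson decarbonylation: the monovalent rhodium complex adds into the formyl C–H bond, CO migrates to the metal and C–H reductive elimination leaves C3 as a methylene group with RhCl(CO)(PPh3)2 as the stable sink, and since no bond at C2 is broken its (S) configuration is kept.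

Compound list
1 | 2-hydroxy-3,4-dimethoxybenzaldehyde | COc1ccc(C=O)c(O)c1OC | starting material
2 | 3,4,5-trimethoxybenzyl chloride | COc1cc(CCl)cc(OC)c1OC | starting material
3 | 3,4-dimethoxy-2-(3,4,5-trimethoxybenzyloxy)benzaldehyde | COc1cc(COc2c(C=O)ccc(OC)c2OC)cc(OC)c1OC | intermediate
4 | (triphenylphosphoranylidene)acetaldehyde | O=CC=P(c1ccccc1)(c1ccccc1)c1ccccc1 | starting material
5 | (E)-3-[3,4-dimethoxy-2-(3,4,5-trimethoxybenzyloxy)phenyl]prop-2-enal | COc1cc(COc2c(/C=C/C=O)ccc(OC)c2OC)cc(OC)c1OC | intermediate
6 | iminium cation of 5 with (R)-2-{bis[3,5-bis(trifluoromethyl)phenyl](trimethylsilyloxy)methyl}pyrrolidine, E-alkene retained (not isolated) | COc1cc(COc2c(/C=C/C=[N+]3CCC[C@@H]3C(O[Si](C)(C)C)(c3cc(cc(c3)C(F)(F)F)C(F)(F)F)c3cc(cc(c3)C(F)(F)F)C(F)(F)F)ccc(OC)c2OC)cc(OC)c1OC | intermediate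
7 | cation formed from 6 by the 1,5-hydride shift: C4 is CH2, C3 is the carbon of an E-enamine of the (R)-amine, O1=C2 is an E-oxocarbenium ion bearing ring B (not isolated) | COc1cc(/C=[O+]/c2c(C/C=C/N3CCC[C@@H]3C(O[Si](C)(C)C)(c3cc(cc(c3)C(F)(F)F)C(F)(F)F)c3cc(cc(c3)C(F)(F)F)C(F)(F)F)ccc(OC)c2OC)cc(OC)c1OC | intermediate
8 | ring-closed iminium cation: trans-(2S,3R)-chroman whose C3 substituent is CH=N+ of the (R)-amine (not isolated) | COc1cc([C@@H]2[C@@H](C=[N+]4CCC[C@@H]4C(O[Si](C)(C)C)(c4cc(cc(c4)C(F)(F)F)C(F)(F)F)c4cc(cc(c4)C(F)(F)F)C(F)(F)F)Cc3ccc(OC)c(OC)c3O2)cc(OC)c1OC | intermediate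
9 | trans-(2S,3S)-7,8-dimethoxy-2-(3,4,5-trimethoxyphenyl)chroman-3-carbaldehyde | COc1cc([C@@H]2[C@@H](C=O)Cc3ccc(OC)c(OC)c3O2)cc(OC)c1OC | intermediate
10 | (2S)-7,8,3',4',5'-pentamethoxyflavan, i.e. (2S)-7,8-dimethoxy-2-(3,4,5-trimethoxyphenyl)chroman | COc1cc([C@@H]2CCc3ccc(OC)c(OC)c3O2)cc(OC)c1OC | target

Total step count: 4. Longest linear sequence: 4 steps (1 to 3 to 5 to 9 to 10).

Steps most likely to fail

Step 3 carries the main risk. The hydride shift may not start, because an aryl benzyl ether is a weaker donor than the amines known to react and the 7-methoxy group lowers the electrophilicity of the iminium ion. The oxocarbenium ion may be hydrolysed, or the benzyl ether cleaved by acid, before ring closure. Closure may also be poorly trans-selective, or C3 may epimerise before separation, and either would lower the enantiopurity at C2. Should closure prove cis-selective instead, the (S)-amine would give the (2S,3R) aldehyde, which leads to the same target. The fallback uses known chemistry only, sets out from 3 and comes back to the route at 10. Claisen–Schmidt condensation of 3 with 3',4',5'-trimethoxyacetophenone (KOH, EtOH) should give the chalcone (E)-3-[3,4-dimethoxy-2-(3,4,5-trimethoxybenzyloxy)phenyl]-1-(3,4,5-trimethoxyphenyl)prop-2-en-1-one F1. Hydrogenation (H2, Pd/C, EtOAc) should saturate the alkene and cleave the benzyl ether to give the phenolic ketone 3-(2-hydroxy-3,4-dimethoxyphenyl)-1-(3,4,5-trimethoxyphenyl)propan-1-one F2. Asymmetric transfer hydrogenation with RuCl[(R,R)-TsDPEN](p-cymene) (divalent ruthenium) in HCO2H/Et3N should give (1R)-3-(2-hydroxy-3,4-dimethoxyphenyl)-1-(3,4,5-trimethoxyphenyl)propan-1-ol F3. Intramolecular Mitsunobu etherification (PPh3, DIAD, THF, 0 °C) should then close ring C with inversion at the carbinol carbon to give 10.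

Step 4 is the second risk. The C3–rhodium intermediate may undergo β-elimination of hydride or of the ring oxygen instead of C–H reductive elimination, or CO extrusion at the secondary centre may be slow enough for thermal decomposition to compete. The fallback sets out from 9 and comes back at 10. Pinnick oxidation (NaClO2, NaH2PO4, 2-methylbut-2-ene, t-BuOH/H2O) should give (2S,3S)-7,8-dimethoxy-2-(3,4,5-trimethoxyphenyl)chroman-3-carboxylic acid F4. Coupling with 1-hydroxypyridine-2(1H)-thione (DCC, CH2Cl2, dark) should give the 2-thioxopyridin-1(2H)-yl ester of that acid F5, used without isolation. Barton reductive decarboxylation (t-BuSH, visible light) should then give 10, with C2 untouched.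

Step 2 is the third risk. The product enal may be olefinated a second time, giving a dienal, or the hindered, electron-rich aldehyde may react sluggishly. The fallback sets out from 3 and comes back at 5. Horner–Wadsworth–Emmons reaction with triethyl phosphonoacetate (NaH, THF) should give ethyl (E)-3-[3,4-dimethoxy-2-(3,4,5-trimethoxybenzyloxy)phenyl]prop-2-enoate F6. Reduction with i-Bu2AlH (CH2Cl2, −78 °C) should give (E)-3-[3,4-dimethoxy-2-(3,4,5-trimethoxybenzyloxy)phenyl]prop-2-en-1-ol F7. Oxidation with MnO2 (CH2Cl2) should then give 5.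

Further compounds
F1 | step 3 | (E)-3-[3,4-dimethoxy-2-(3,4,5-trimethoxybenzyloxy)phenyl]-1-(3,4,5-trimethoxyphenyl)prop-2-en-1-one | COc1cc(COc2c(/C=C/C(=O)c3cc(OC)c(OC)c(OC)c3)ccc(OC)c2OC)cc(OC)c1OC
F2 | step 3 | 3-(2-hydroxy-3,4-dimethoxyphenyl)-1-(3,4,5-trimethoxyphenyl)propan-1-one | COc1cc(C(=O)CCc2ccc(OC)c(OC)c2O)cc(OC)c1OC
F3 | step 3 | (1R)-3-(2-hydroxy-3,4-dimethoxyphenyl)-1-(3,4,5-trimethoxyphenyl)propan-1-ol | COc1cc([C@H](O)CCc2ccc(OC)c(OC)c2O)cc(OC)c1OC
F4 | step 4 | (2S,3S)-7,8-dimethoxy-2-(3,4,5-trimethoxyphenyl)chroman-3-carboxylic acid | COc1cc([C@@H]2[C@@H](C(=O)O)Cc3ccc(OC)c(OC)c3O2)cc(OC)c1OC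
F5 | step 4 | 2-thioxopyridin-1(2H)-yl (2S,3S)-7,8-dimethoxy-2-(3,4,5-trimethoxyphenyl)chroman-3-carboxylate | COc1cc([C@@H]2[C@@H](C(=O)ON4C=CC=CC4=S)Cc3ccc(OC)c(OC)c3O2)cc(OC)c1OC
F6 | step 2 | ethyl (E)-3-[3,4-dimethoxy-2-(3,4,5-trimethoxybenzyloxy)phenyl]prop-2-enoate | CCOC(=O)/C=C/c1ccc(OC)c(OC)c1OCc1cc(OC)c(OC)c(OC)c1
F7 | step 2 | (E)-3-[3,4-dimethoxy-2-(3,4,5-trimethoxybenzyloxy)phenyl]prop-2-en-1-ol | OC/C=C/c1ccc(OC)c(OC)c1OCc1cc(OC)c(OC)c(OC)c1
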